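What I wanted from these flasks was the leftover: the L still free when the feed of D stops.

| setting | Friday's | Monday's | dawn | spring |
|---|---|---|---|---|
| D | 16 mM (fed, over 2.5 min) | 16 mM (fed, over 2.5 min) | 16 mM (fed, over 2.5 min) | 16 mM (fed, over 2.5 min) |
| L | 10 mM | 14 mM | 17.0 mM | 22.0 mM |
| remark | run made earlier | run made earlier |  |  |
| time |  |  | 2.5 min | 2.5 min |

| run | time / s | D / % | E / % |
|---|---|---|---|
| Friday's | 10.0 | 7.1 | 0.9 |
| Friday's | 15.0 | 10.1 | 0 |
| Friday's | 25.0 | 15.1 | 2.6 |
| Friday's | 50.0 | 24.5 | 8.2 |
| Friday's | 80.0 | 36.5 | 15.5 |
| Monday's | 10.0 | 5.7 | 1.5 |
| Monday's | 15.0 | 10.1 | 1.6 |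
| Monday's | 25.0 | 12.2 | 3.2 |
| Monday's | 50.0 | 21.5 | 13.1 |
| Monday's | 80.0 | 33.4 | 20.7 |

(each reading ± 1 percentage point)

- percentages count the whole charge, also what has not yet gone in

* part of the D that has reacted at the end, dawn
* part of the D that has reacted at the end, spring
* what raising the concentration of L from its lowest to its highest value here does to the part of the D that has reacted (changes below 5 percentage points count as none) (it rises / no change / it falls)

L was never read, so I reckoned it from E. I called the area under D's percent curve the exposure, taken as a triangle, half the D share times the time. If the rate goes as [D][L] and each E costs a fixed amount of L, free L halves at each fixed step of exposure. In Friday's run, that step went from 30.2 s at 50.0 s to 35.5 s at 80.0 s with one L per E, but from 13.9 s to 14.8 s with two, so I took two, as a leaning, and kept this last reading as the half-exposure, the exposure that halves free L.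

Counting two L per E, the reacted share when the feed ends is a mark, [L]/(2[D]) of the charges, here 53.1% for dawn and 68.8% for spring, times one minus the leftover share, with L the limiting reagent.

The mark moves 16 percentage points for 5.00 mM more L, and the D charge enters it inversely, so these must be good. The half-exposure enters through the correction: taking Friday's lower value moves dawn by 0.94 points.

With all D in at the end, its share is one minus the reacted share, so I started from a half and went round until it stood: 45.4% for dawn, 54.9% for spring.

The forecast said 46% for dawn and 56% for spring, and of the trend it rises: “more L raises conversion”.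

The flask gave 45.3% for dawn and 55.1% for spring; with more L, it rises. On the D shares it held at the end, the half-exposure leaves 14.6% and 20.6% of the L; free L stood at 15% and 20%.

    E → X (k = 1.15 × 10⁻⁴ s⁻¹)
    L + Q ⇌ G, settled at all times (K = 3.70 × 10⁵ M⁻¹)
    L + Q ⇌ Z, settled at all times (K = 16000 M⁻¹)
    Q → J (k = 0.0454 s⁻¹)
    D + L → Q + E (k = 1.42 M⁻¹ s⁻¹)

In spring, Q by itself turns into J with a half-life of 0.25 min, shorter than the 2.1 min of L in the step to E at 1.29 min. Yet at the end G stood at 8.43 mM, far above J at 0.00903 mM.

In the neighbour like spring but charged with 27 mM of D, the half-exposure shrinks with the charge to 8.75 s, the mark is 40.7%, and going round gives 39.6%; the computed flask gave 39.2%.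

The earlier runs and the new flask were computed with constants of no real substance, noise included.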